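**Plan**
- Retrosynthesis: cut the C8–O acyl bond, then the C4–OH bond (late oxidation of C4–H). Next rejoin O8 and the ester carbon on C3 into one ketone carbon bridging C3 and C8 (retro-Baeyer–Villiger). Finally cut C3–C4 and C7–C8 together (retro (4+3)) to 2-methylfuran and a cycloheptenone epoxide fused to ring A.
- Enabling feature: O, C4, C5=C6 and C7 form a 2,5-dihydrofuran spanning a carbocycle, which is the oxygen bridge and etheno bridge of a furan–oxyallyl adduct. C8 (oxygen) and C3 (carboxyl carbon) are the two α-carbons of a single ketone after oxygen insertion.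
- Forward order: ring A from (R)-α-phellandrene (ketene [2+2], ring opening); the seven-membered enone by ring-closing metathesis; epoxy enol silane; the (4+3) cycloaddition with 2-methylfuran closes the nine-membered oxacycle (O, C4, C3, C2, C1, C10, C9, C8, C7) last, the five-membered ring arriving intact as the furan. The one-carbon bridge is then converted into C8–OH and CO2Me.
- Stereochemistry: C14 from the chiral pool; C1 and C10 from ketene addition anti to isopropyl; C8, C7 and C4 from the cycloaddition, whose face is set by an epoxide placed through reagent-controlled reduction and hydroxyl-directed epoxidation; O8 by retentive oxygen insertion; the C2=C3 geometry and the C4 hemiketal by the bridged ring.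

Key step: step 14

Remark: carbons are numbered as in the sarcodictyins (C1/C10 ring fusion, C11=C12 in ring A, isopropyl on C14, ester on C3, hemiketal C4, methyl on C7, acyloxy on C8); C15 is the temporary bridging carbon that ends as the ester carbonyl carbon.
Assumption: (R)-α-phellandrene of high enantiomeric purity and (E)-3-(1-methylimidazol-4-yl)prop-2-enoic acid are taken as purchasable.

Step 1
Reactants: 1 (R)-α-phellandrene
Product: 3 cis-fused cyclobutanone, via dichlorocyclobutanone 2 (not isolated)
Conditions: Cl3CCOCl, Zn, Et2O, ultrasound, 20 °C; then AcOH, Zn, 50 °C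
Reagents that add atoms: trichloroacetyl chloride ClC(=O)C(Cl)(Cl)Cl
Why: Ketene [2+2] cycloaddition followed by reductive dechlorination: dichloroketene made in the flask should add to the disubstituted double bond of the diene with its carbonyl carbon at the diene terminus (future C1) and on the face opposite the isopropyl group, which sets the cis relation of the C1 and C10 branches and their trans relation to the C14 isopropyl group, and zinc in acetic acid then removes both chlorines.

Step 2
Reactants: 3 cis-fused cyclobutanone
Product: 5 ester acetal, via enaminone 4 (not isolated)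
Conditions: t-BuOCH(NMe2)2, 60 °C; then p-TsOH·H2O, MeOH, 65 °C
Reagents that add atoms: tert-butoxybis(dimethylamino)methane CC(C)(C)OC(N(C)C)N(C)C; methanol CO
Why: Condensation of the ketone α-methylene with Bredereck's reagent and acid-promoted retro-Claisen opening of the strained vinylogous amide in methanol should give the methyl ester (C2) on C1 and the dimethyl acetal (C8) on the C9 methylene without touching the ring stereocentres.

Step 3
Reactants: 5 ester acetal
Product: 6 aldehyde acetal
Conditions: (i-Bu)2AlH, CH2Cl2, −78 °C; aqueous potassium sodium tartrate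
Reagents that add atoms: none
Why: Partial ester reduction with (i-Bu)2AlH at low temperature, whose tetrahedral aluminium alkoxide collapses only on work-up, should stop at the aldehyde and leave the α-stereocentre C1 unchanged.

Step 4
Reactants: 6 aldehyde acetal
Product: 7 vinyl acetal
Conditions: Ph3PCH3Br, KN(SiMe3)2, THF, −78 to 0 °C
Reagents that add atoms: methyltriphenylphosphonium bromide C[P+](c1ccccc1)(c1ccccc1)c1ccccc1.[Br-]
Why: Wittig methylenation with the non-stabilised ylide should turn the aldehyde into the C1 vinyl group whose inner carbon is C2.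

Step 5
Reactants: 7 vinyl acetal
Product: 8 C8 aldehyde
Conditions: aqueous HCl (1 mol/L), THF, 23 °C
Reagents that add atoms: water O
Why: Acid-catalysed acetal hydrolysis should unmask the C8 aldehyde while the two alkenes are inert to dilute acid.

Step 6
Reactants: 8 C8 aldehyde
Product: 10 C15 aldehyde, via methyl enol ether 9 (not isolated)
Conditions: Ph3P(CH2OMe)Cl, KN(SiMe3)2, THF, 0 °C; then aqueous HCl (2 mol/L), THF, 23 °C
Reagents that add atoms: (methoxymethyl)triphenylphosphonium chloride COC[P+](c1ccccc1)(c1ccccc1)c1ccccc1.[Cl-]; water O
Why: Wittig reaction with (methoxymethylene)triphenylphosphorane and acid hydrolysis of the enol ether, the standard one-carbon homologation of aldehydes, should add C15 as the new aldehyde carbon.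

Step 7
Reactants: 10 C15 aldehyde
Product: 11 C15 vinyl carbinol
Conditions: CH2=CHMgBr, THF, −78 °C
Reagents that add atoms: vinylmagnesium bromide C=C[Mg]Br
Why: Grignard 1,2-addition of the vinyl nucleophile should bring in C3 and give both C15 epimers, which does not matter because this centre is oxidised in step 9.

Step 8
Reactants: 11 C15 vinyl carbinol
Product: 12 cycloheptenol
Conditions: second-generation Grubbs catalyst RuCl2(=CHPh)(H2IMes)(PCy3) (5 mol%), CH2Cl2 (5 mmol/L), 40 °C
Reagents that add atoms: none
Why: Ring-closing metathesis between the two monosubstituted alkenes should close the cis-fused seven-membered ring with loss of ethylene, the trisubstituted ring A alkene being too hindered to compete.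

Step 9
Reactants: 12 cycloheptenol
Product: 13 cycloheptenone
Conditions: Dess–Martin periodinane, NaHCO3, CH2Cl2, 23 °C
Reagents that add atoms: none
Why: Dess–Martin oxidation of the allylic alcohol should give the conjugated cycloheptenone and merge the two C15 epimers.

Step 10
Reactants: 13 cycloheptenone
Product: 14 (S)-cycloheptenol
Conditions: (R)-2-methyl-CBS-oxazaborolidine (20 mol%), catecholborane, toluene, −78 °C
Reagents that add atoms: none
Why: Corey–Bakshi–Shibata reduction, with the alkenyl arm as the large substituent, should deliver hydride under reagent control and give the (S)-carbinol, whose hydroxyl lies on the concave face of the cis-fused bicycle, trans to H1 and H10.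

Step 11
Reactants: 14 (S)-cycloheptenol
Product: 15 epoxy alcohol
Conditions: VO(acac)2 (5 mol%), t-BuOOH, CH2Cl2, 0 °C
Reagents that add atoms: tert-butyl hydroperoxide CC(C)(C)OO
Why: Hydroxyl-directed epoxidation with VO(acac)2 and tert-butyl hydroperoxide should put the oxirane syn to the C15 hydroxyl, hence on the concave face that direct nucleophilic epoxidation of enone 13 would avoid, and should spare the isolated ring A alkene.

Step 12
Reactants: 15 epoxy alcohol
Product: 16 epoxy ketone
Conditions: Dess–Martin periodinane, NaHCO3, CH2Cl2, 23 °C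
Reagents that add atoms: none
Why: Dess–Martin oxidation should regenerate the ketone under non-basic conditions that leave the oxirane closed.

Step 13
Reactants: 16 epoxy ketone
Product: 17 epoxy enol silane
Conditions: LiN(SiMe3)2, Et3SiCl, THF, −78 °C
Reagents that add atoms: chlorotriethylsilane CC[Si](Cl)(CC)CC
Why: Kinetic enolisation at C8, the only α-methylene, with in situ O-silylation should give the triethylsilyl enol ether, that is the latent 2-silyloxyallyl unit C8–C15–C3.

Step 14
Reactants: 17 epoxy enol silane; 18 2-methylfuran
Product: 20 bridged hydroxy ketone, via triethylsilyl ether 19 (not isolated)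
Conditions: 2-methylfuran (5 equiv), Et3SiOTf (10 mol%), CH2Cl2, −78 °C; then HF·pyridine, THF, 0 °C
Reagents that add atoms: none
Why: The silyl triflate silylates the oxirane oxygen, the free α-carbon of 2-methylfuran opens the activated epoxide at C3 with inversion while the enol silane supplies the electrons, and the furanium carbon C7 is then captured by C8, after which the silyl group on the carbonyl oxygen is passed on to the next epoxide; the net change is a (4+3) cycloaddition of a 2-silyloxyallyl cation equivalent to a furan. The closest known reaction type is the silyl-triflate-catalysed (4+3) cycloaddition of epoxy enol silanes with furans, itself a variant of the oxyallyl cation–furan cycloaddition. The nine-membered oxacycle (O, C4, C3, C2, C1, C10, C9, C8, C7) is closed by intermolecular annulation, the bonds C3–C4 and C7–C8 joining the two furan α-carbons to the termini of the allyl unit held in the seven-membered ring, with C15 left as a temporary one-carbon bridge. C3 and C8 are set by attack anti to the concave epoxide, which puts both new bonds on the convex face beside H1 and H10, and C7 and C4 follow from the compact arrangement in which the furan oxygen and not the C5–H/C6–H edge lies over the ring methylenes of the cyclic allyl unit. The step needs regioselectivity (methyl-bearing carbon to C8), which the substrate secures because only the unsubstituted furan α-position can attack the epoxide carbon, facial selectivity, which the epoxide configuration secures, and compact over extended selectivity, which rests on the steric argument alone and is the least certain. HF·pyridine then cleaves the triethylsilyl ether at O2 so that the alcohol is isolated.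

Step 15
Reactants: 20 bridged hydroxy ketone
Product: 21 bridged keto mesylate
Conditions: MsCl, Et3N, CH2Cl2, 0 °C
Reagents that add atoms: methanesulfonyl chloride CS(=O)(=O)Cl
Why: Mesylation of the only hydroxyl should make O2 a leaving group for step 17 and an electron-withdrawing neighbour of C3 for step 16, while elimination is blocked at this stage because the bridgehead C3–H cannot be enolised toward the one-carbon bridge and is syn to the mesylate.

Step 16
Reactants: 21 bridged keto mesylate
Product: 22 bridged lactone
Conditions: Me3SiOOSiMe3, SnCl4 (10 mol%), trans-cyclohexane-1,2-diamine (10 mol%), 4 Å molecular sieves, CH2Cl2, 23 °C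
Reagents that add atoms: bis(trimethylsilyl) peroxide C[Si](C)(C)OO[Si](C)(C)C
Why: Baeyer–Villiger oxidation with bis(trimethylsilyl) peroxide and SnCl4, a reagent pair that does not epoxidise alkenes, should insert oxygen into the C15–C8 bond with retention at C8, because C3 is flanked by the β-mesyloxy group and a second β-oxygen and therefore migrates less readily.

Step 17
Reactants: 22 bridged lactone
Product: 24 4-deoxy hydroxy enoate, via mesyloxy hydroxy ester 23 (not isolated)
Conditions: K2CO3, MeOH, 0 to 23 °C
Reagents that add atoms: methanol CO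
Why: Methanolysis of the strained bridged lactone should release the C8 hydroxyl and the C3 methyl ester, and E1cB elimination of the β-mesylate should then give the enoate, whose C2=C3 bond can only be cis within the bridged nine-membered ring.

Step 18
Reactants: 24 4-deoxy hydroxy enoate
Product: 25 C8 alcohol hemiketal
Conditions: DDQ, CH2Cl2/pH 7 phosphate buffer (10:1), 0 to 23 °C
Reagents that add atoms: water O
Why: Oxidative C–H functionalisation of an allylic ether with DDQ: hydride abstraction from C4–H, which is tertiary, next to the ring oxygen and doubly allylic, should give an oxocarbenium ion that cannot aromatise because C7 is quaternary and that water captures from the face opposite the carbon bridge, the only mode that keeps the nine-membered ring cis-bridged, so that the hemiketal forms with the required configuration.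

Step 19
Reactants: 25 C8 alcohol hemiketal; 26 (E)-N-methylurocanic acid
Product: 28 sarcodictyin A, via mixed anhydride 27 (not isolated)
Conditions: 26, 2,4,6-trichlorobenzoyl chloride, Et3N, THF, 23 °C; then 25, DMAP, toluene, 60 °C
Reagents that add atoms: none
Why: Yamaguchi esterification through the mixed anhydride should acylate the secondary C8 hydroxyl only, the tertiary hemiketal hydroxyl at C4 being too hindered to react.

**Compound list**
1 | (R)-α-phellandrene, (5R)-2-methyl-5-(propan-2-yl)cyclohexa-1,3-diene | C1=CC(C)=CC[C@@H]1C(C)C | starting material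
2 | 8,8-dichloro-2-methyl-5-(propan-2-yl)bicyclo[4.2.0]oct-2-en-7-one, cis ring fusion, isopropyl trans to the C6–C7 bond | O=C1[C@@H]2[C@@H](C(C)C)CC=C(C)[C@@H]2C1(Cl)Cl | intermediate
3 | 2-methyl-5-(propan-2-yl)bicyclo[4.2.0]oct-2-en-7-one, same configuration as 2 | O=C1[C@@H]2[C@@H](C(C)C)CC=C(C)[C@@H]2C1 | intermediate
4 | (E)-8-[(dimethylamino)methylidene]-2-methyl-5-(propan-2-yl)bicyclo[4.2.0]oct-2-en-7-one | O=C1[C@@H]2[C@@H](C(C)C)CC=C(C)[C@@H]2/C1=C\N(C)C | intermediate
5 | methyl 2-(2,2-dimethoxyethyl)-3-methyl-6-(propan-2-yl)cyclohex-3-ene-1-carboxylate, ester cis to the acetal chain and trans to isopropyl | COC(=O)[C@@H]1[C@@H](C(C)C)CC=C(C)[C@@H]1CC(OC)OC | intermediate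
6 | 2-(2,2-dimethoxyethyl)-3-methyl-6-(propan-2-yl)cyclohex-3-ene-1-carbaldehyde, same configuration as 5 | O=C[C@@H]1[C@@H](C(C)C)CC=C(C)[C@@H]1CC(OC)OC | intermediate
7 | 6-(2,2-dimethoxyethyl)-5-ethenyl-1-methyl-4-(propan-2-yl)cyclohex-1-ene, vinyl cis to the acetal chain and trans to isopropyl | C=C[C@@H]1[C@@H](C(C)C)CC=C(C)[C@@H]1CC(OC)OC | intermediate
8 | 2-[6-ethenyl-2-methyl-5-(propan-2-yl)cyclohex-2-en-1-yl]acetaldehyde | C=C[C@@H]1[C@@H](C(C)C)CC=C(C)[C@@H]1CC=O | intermediate
9 | 1-methoxy-3-[6-ethenyl-2-methyl-5-(propan-2-yl)cyclohex-2-en-1-yl]prop-1-ene, E/Z mixture | C=C[C@@H]1[C@@H](C(C)C)CC=C(C)[C@@H]1CC=COC | intermediate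
10 | 3-[6-ethenyl-2-methyl-5-(propan-2-yl)cyclohex-2-en-1-yl]propanal | C=C[C@@H]1[C@@H](C(C)C)CC=C(C)[C@@H]1CCC=O | intermediate
11 | 5-[6-ethenyl-2-methyl-5-(propan-2-yl)cyclohex-2-en-1-yl]pent-1-en-3-ol, both carbinol epimers | C=C[C@@H]1[C@@H](C(C)C)CC=C(C)[C@@H]1CCC(O)C=C | intermediate
12 | 1-methyl-4-(propan-2-yl)-4,4a,7,8,9,9a-hexahydro-3H-benzo[7]annulen-7-ol, cis ring fusion, isopropyl trans to the C4a–C5 bond, both C7 epimers | OC1CC[C@H]2C(C)=CC[C@H](C(C)C)[C@H]2C=C1 | intermediate
13 | 1-methyl-4-(propan-2-yl)-3,4,4a,8,9,9a-hexahydro-7H-benzo[7]annulen-7-one, cis ring fusion | O=C1CC[C@H]2C(C)=CC[C@H](C(C)C)[C@H]2C=C1 | intermediate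
14 | (7S)-alcohol of 13, hydroxyl trans to the ring-fusion hydrogens | O[C@H]1CC[C@H]2C(C)=CC[C@H](C(C)C)[C@H]2C=C1 | intermediate
15 | 5,6-epoxide of 14, oxirane cis to the hydroxyl | O[C@H]1CC[C@H]2C(C)=CC[C@H](C(C)C)[C@H]2[C@H]3O[C@@H]13 | intermediate
16 | 5,6-epoxy-7-ketone, oxirane trans to the ring-fusion hydrogens | O=C1CC[C@H]2C(C)=CC[C@H](C(C)C)[C@H]2[C@H]3O[C@@H]13 | intermediate
17 | triethylsilyl enol ether of 16 (C8=C15 enol silane, C2–C3 oxirane) | CC[Si](CC)(CC)OC1=CC[C@H]2C(C)=CC[C@H](C(C)C)[C@H]2[C@H]3O[C@@H]13 | intermediate
18 | 2-methylfuran | Cc1ccco1 | starting material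
19 | (4+3) adduct as its C2 triethylsilyl ether: C15 ketone bridging C3 and C8 of the 4,7-oxygen-bridged ten-membered ring | O=C1[C@@H]2[C@H](O[Si](CC)(CC)CC)[C@@H]3[C@@H](C(C)C)CC=C(C)[C@@H]3C[C@H]1[C@]3(C)C=C[C@H]2O3 | intermediate
20 | (4+3) adduct alcohol: C15 ketone bridging C3 and C8, H on C4, methyl on C7, C5=C6 and C11=C12 alkenes, C2 hydroxyl trans to the C3–C4 bond | O=C1[C@@H]2[C@H](O)[C@@H]3[C@@H](C(C)C)CC=C(C)[C@@H]3C[C@H]1[C@]3(C)C=C[C@H]2O3 | intermediate
21 | C2 methanesulfonate of 20 | O=C1[C@@H]2[C@H](OS(C)(=O)=O)[C@@H]3[C@@H](C(C)C)CC=C(C)[C@@H]3C[C@H]1[C@]3(C)C=C[C@H]2O3 | intermediate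
22 | lactone of 21 with oxygen inserted between C15 and C8 | O=C1[C@@H]2[C@H](OS(C)(=O)=O)[C@@H]3[C@@H](C(C)C)CC=C(C)[C@@H]3C[C@H](O1)[C@]3(C)C=C[C@H]2O3 | intermediate
23 | methyl ester on C3 (saturated), C2 mesylate, free C8 hydroxyl, 4,7-oxygen bridge | COC(=O)[C@@H]1[C@H](OS(C)(=O)=O)[C@@H]2[C@@H](C(C)C)CC=C(C)[C@@H]2C[C@H](O)[C@]2(C)C=C[C@H]1O2 | intermediate
24 | 4-deoxy-8-O-de(urocanoyl)sarcodictyin A (H on C4) | COC(=O)/C1=C/[C@@H]2[C@@H](C(C)C)CC=C(C)[C@@H]2C[C@H](O)[C@]2(C)C=C[C@H]1O2 | intermediate
25 | 8-O-de(urocanoyl)sarcodictyin A (C8 alcohol, C4 hemiketal) | COC(=O)/C1=C/[C@@H]2[C@@H](C(C)C)CC=C(C)[C@@H]2C[C@H](O)[C@]2(C)C=C[C@@]1(O)O2 | intermediate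
26 | (E)-3-(1-methyl-1H-imidazol-4-yl)prop-2-enoic acid | OC(=O)/C=C/c1cn(C)cn1 | starting material
27 | mixed anhydride of 26 with 2,4,6-trichlorobenzoic acid | O=C(/C=C/c1cn(C)cn1)OC(=O)c1c(Cl)cc(Cl)cc1Cl | intermediate
28 | sarcodictyin A | COC(=O)/C1=C/[C@@H]2[C@@H](C(C)C)CC=C(C)[C@@H]2C[C@H](OC(=O)/C=C/c2cn(C)cn2)[C@]2(C)C=C[C@@]1(O)O2 | target

**Step count and risks**
Total step count: 19. Longest linear sequence: 19 steps (1 to 28).

Steps most likely to fail:

Step 14. The cycloaddition may stop after the first C–C bond, with rearomatisation of the furan instead of closure at C8, or it may show poor compact over extended selectivity. The fallback sets out from epoxy enol silane 17 and replaces the concerted epoxide opening by stepwise generation of a free 2-silyloxyallyl cation. Bromotrimethylsilane (CH2Cl2, −78 °C) should open the oxirane at C3 with inversion and give the 2-silyloxyallyl bromide F1. AgOTf then abstracts bromide in the presence of 2-methylfuran 18 (CH2Cl2/MeNO2, −78 °C), and the cation should add the furan on the face anti to the C2 silyloxy group, again the convex face, to give the adduct trimethylsilyl ether F2. HF·pyridine cleaves the silyl ether and the route is rejoined at bridged hydroxy ketone 20.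

Step 18. Hydride abstraction may be too slow because the ester-bearing alkene destabilises the cation, or the oxidant may attack the allylic positions of ring A. The fallback sets out from 24 and uses hydrogen-atom abstraction instead of hydride abstraction. Rh2(cap)4 (dirhodium tetrakis(caprolactamate)) with tert-butyl hydroperoxide (K2CO3, CH2Cl2, 23 °C) should remove the weakest hydrogen, that on C4, and give the mixed tert-butyl peroxy ketal F3. Reduction of its O–O bond with Zn in AcOH returns the route at hemiketal 25.

Step 10. Catalyst and substrate may work against each other, giving a poor ratio of C15 epimers; any wrong epimer would end as the convex epoxide and then as the wrong face in step 14. The fallback sets out from cycloheptenone 13 and goes straight to epoxy ketone 16, replacing steps 10 to 12. It is an iminium-catalysed asymmetric Weitz–Scheffer epoxidation with aqueous H2O2 and a 9-amino-9-deoxy-epi-cinchona alkaloid bis(trifluoroacetate) salt in dioxane, the pseudoenantiomer being chosen for delivery to the concave face. No new compound arises (F0).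

Further compounds
F1 | step 14 | 2-silyloxyallyl bromide: C8=C15 triethylsilyl enol ether, bromine on C3 on the convex face, trimethylsilyloxy on C2 on the concave face | CC[Si](CC)(CC)OC1=CC[C@H]2C(C)=CC[C@H](C(C)C)[C@H]2[C@@H](O[Si](C)(C)C)[C@@H]1Br
F2 | step 14 | C2 trimethylsilyl ether of bridged hydroxy ketone 20 | O=C1[C@@H]2[C@H](O[Si](C)(C)C)[C@@H]3[C@@H](C(C)C)CC=C(C)[C@@H]3C[C@H]1[C@]3(C)C=C[C@H]2O3
F3 | step 18 | C4 tert-butyl peroxy ketal of 24 | COC(=O)/C1=C/[C@@H]2[C@@H](C(C)C)CC=C(C)[C@@H]2C[C@H](O)[C@]2(C)C=C[C@@]1(OOC(C)(C)C)O2
F0 | step 10 | none | none
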